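**Remark on the chemistry.** Ring A is numbered with the carboxyl carbon at C1, hydroxyl at C2, the ester oxygen at C4 and pentyl at C6. Ring B is numbered with the ester carbonyl at C1', hydroxyl at C2', chlorine at C3', methoxy at C4' and propyl at C6'. The structures of 9, 11 and 13 agree atom by atom with the target and are used as drawn. Assumption: 1 and 10 are purchased, and 12 is used from a cylinder at balloon pressure.

## Structural features

The target is a depside in which two benzene rings, ring A and ring B, are joined only by an aryl ester whose carbonyl carbon is bonded to C1' of ring B and whose oxygen is bonded to C4 of ring A. Ring A is the olivetolic acid nucleus, with a free carboxylic acid at C1, a hydroxyl at C2 that is hydrogen-bonded to that acid, and a pentyl chain at C6. Ring B is pentasubstituted, with the ester carbonyl at C1', a hydroxyl at C2', chlorine at C3', methoxy at C4' and propyl at C6', so that only C5' carries hydrogen. There is no stereocentre and no ring besides the two arenes. Three points are fragile: the salicylic-type acid of ring A, which decarboxylates on heating or in strong acid; the aryl ester, which hydroxide and other nucleophiles cleave or transpose; and the C3'–Cl bond, which forcing reduction can remove. The first difficulty is that the ester carbonyl lies between two ortho substituents (the C2' oxygen and the C6' propyl), so acylation with a ring B acid derivative is slow. The second is that the contiguous C1'–C4' pattern, with chlorine between two oxygens, cannot be set reliably by electrophilic substitution. The key step exploits the fact that the ester carbonyl is a single carbon between C1' and the C4 oxygen, so it can be inserted as carbon monoxide between a C1' iodide and the C4 hydroxyl.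

## Logic of the disconnections

**14 to 13.** The two O–CH2Ph bonds of 13 are cut, one at the C2' oxygen and one at the C1 carboxyl. Both functions must be masked during the union, and one neutral hydrogenolysis removes both masks. The skeleton does not change, but the end game shrinks to one operation without base or heat. The forward step must cleave benzylic C–O bonds while leaving C3'–Cl, the aryl ester and the acid intact.

**13 to 9, 11 and 12.** The C1'–carbonyl bond and the carbonyl–O(C4) bond are cut together. The hindered ring B acid is therefore never prepared or activated. The problem falls into two arenes of similar size and a one-carbon unit. The forward step needs palladium to enter the C–I bond and ignore C–Cl, insertion of 12 to beat side reactions at the crowded metal centre, and the C4 hydroxyl of 11 to react in preference to the C2 hydroxyl.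

**11 to 10.** The ester O–CH2Ph bond is cut. The benzyl ester masks the acid and keeps the C2 hydroxyl tied up in a hydrogen bond, which is what differentiates the two phenols. This leads back to a purchasable acid. The forward step must alkylate the carboxylate only and run cold enough to avoid decarboxylation.

**9 to 8 to 7.** The ether O–CH2Ph bond of 9 and then the O–C(=O)N bond of 7 are cut. The carbamate that steers the metalations could not be removed after the union without destroying the aryl ester, so it is exchanged for benzyl beforehand. The forward steps must cleave a shielded carbamate without touching the C–I bond and then alkylate a phenol flanked by two halogens.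

**7 to 5 (through 6).** The C1'–I bond is cut. Once chlorine fills the site between the oxygens, the carbamate has one ortho hydrogen left, which is the carbon that will carry the ester carbonyl. The forward step needs the carbamate to outrank the methoxy group as director and the anion to stay cold so the carbamoyl group does not migrate.

**5 to 3 (through 4).** The C3'–Cl bond is cut. The hydrogen between carbamate and methoxy is the most acidic on the ring, so the chlorine goes in there first and with certainty. The forward step only requires that this metalation precede the other.

**3 to 2 to 1.** The O–C(=O)N bond and the O–CH3 bond are cut, which leads to a symmetrical, purchasable resorcinol. The cost is a desymmetrisation: mono-methylation of two equivalent hydroxyls is statistical and depends on stoichiometry and recycling.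

## Other disconnections considered

**Alternative 1:** Ring B is cut at C3'–C4' and C1'–C6'. Forward, 4-chloro-1-ethoxy-1,3-bis(trimethylsilyloxy)buta-1,3-diene A1 and 1,1-dimethoxyhex-1-en-3-one A2 would be combined under TiCl4. The chlorinated terminus of A1 adds to the acetal carbon of A2 with loss of one methoxy group, and C2 of A1 (the carbon between its two oxygen-bearing carbons) then closes onto the ketone of A2 by aldol condensation and dehydration. The product would be ethyl 3-chloro-2-hydroxy-4-methoxy-6-propylbenzoate A3.
- In its favour: the whole ring B pattern is fixed by the connectivity of the two acyclic pieces A1 and A2, with no organolithium chemistry and no halogenation of an arene. On regiocontrol of ring B this plan is the better one, and the ring B core A3 would be reached in about as few steps as 9.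
- Against it here: A3 is a hindered, hydrogen-bonded ethyl salicylate. It would need O-protection, forcing saponification, activation and classical acylation of the C4 hydroxyl of 11. The hardest bond of the target is then made in the way the chosen plan avoids. The chlorine on the nucleophilic terminus of A1 should also lower its reactivity.
- Comparison: the cyclocondensation and the carbonylation are both established reaction types, so mechanistic risk is about equal. The total would be about nine or ten steps, which is equal or slightly worse. The chosen plan is stronger where the two rings are joined; the alternative is stronger in building ring B.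

**Alternative 2:** Ring A is cut at C1–C6 and C2–C3. Forward, the sodium enolate of dibenzyl malonate A4 would add to (E)-non-3-en-2-one A5 in a Michael reaction at the pentyl-bearing carbon of A5. The methyl ketone of the adduct would then close onto one ester carbonyl that came from A4 in a Claisen condensation to give benzyl 2,4-dioxo-6-pentylcyclohexane-1-carboxylate A6 as the racemic trans compound. The C4 enol oxygen of A6 would later be acylated with a ring B acyl donor and the ring dehydrogenated to the arene.
- In its favour: A4 and A5 are cheap acyclic feedstocks, the ring construction is dependable, and the benzyl ester is present from the start. On material cost and on reliability of the ring-forming step it is the equal of the chosen plan. The two stereocentres of A6 vanish on aromatisation, so their configuration does not matter.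
- Against it here: ring A is purchasable as 10, so making it from A4 and A5 adds steps for no structural gain. The hindered ring B acid derivative is still needed. The enol ester from A6 is itself an acyl-transfer agent, open to oxygen-to-carbon acyl shift and to cleavage. The aromatising oxidation would have to run in the presence of the electron-rich ring B, whose C5'–H is open to halogenation, and of this labile ester.
- Comparison: the key step is sound, but the route is several steps longer and carries its risk in the late acylation and oxidation. The chosen plan joins two finished arenes under neutral, non-oxidising conditions.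

**Alternative 3:** Ring B is cut at C1'–C2' and C5'–C6'. Forward, benzyl 4-(hex-2-ynoyloxy)-2-hydroxy-6-pentylbenzoate A7 and 2-chloro-1,3-dimethoxy-1-(trimethylsilyloxy)buta-1,3-diene A8 would undergo a Diels–Alder reaction. The CH2 terminus of A8 bonds to the propyl-bearing alkyne carbon of A7 and the ketene-acetal carbon of A8 bonds to the alkyne carbon next to the ester carbonyl. The adduct aromatises when its ketal carbon expels the methoxy group and the remaining oxygen sheds its silyl group, which leaves the C2' hydroxyl free. The product would be benzyl 4-[(3-chloro-2-hydroxy-4-methoxy-6-propylbenzoyl)oxy]-2-hydroxy-6-pentylbenzoate A9.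
- In its favour: the ester bond is made on an unhindered alkynoic acid, ring B is built directly on ring A, the C2' hydroxyl needs no protecting group, and A9 is one hydrogenolysis away from 14. At about six steps it is better than the chosen plan on step count and on protecting-group economy.
- Against it here: A8 is a moisture-sensitive ketene-acetal diene with an internal chlorine that lowers its reactivity and disfavours the reactive conformation. A7 is a sluggish dienophile because of the alkyl substituent on its alkyne. The heating the cycloaddition would then need invites silyl transfer to the free C2 hydroxyl and attack of the ketene acetal on the aryl ester.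
- Comparison: the alternative is shorter but depends on one cycloaddition between two poorly matched partners. The chosen plan is longer, but each step is of a well-charted type and its selectivities rest on bond strength and hydrogen bonding.

Key step: step 8

## Steps

Step 1
Reactants: 1 5-propylresorcinol
Product: 2 3-methoxy-5-propylphenol
Conditions: MeI (1.0 equiv), K2CO3, acetone, reflux; unreacted 1 recovered and recycled
Reagents that add atoms: iodomethane, CI
Why: Williamson O-methylation of a phenoxide (SN2 at iodomethane); the two hydroxyls of 1 are equivalent, so only one mono-ether can form, and the limiting amount of MeI should hold double methylation down while 1 and the dimethyl ether are separable by acidity and polarity.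

Step 2
Reactants: 2 3-methoxy-5-propylphenol
Product: 3 3-methoxy-5-propylphenyl N,N-diethylcarbamate
Conditions: ClC(O)NEt2, K2CO3, MeCN, reflux
Reagents that add atoms: N,N-diethylcarbamoyl chloride, CCN(CC)C(Cl)=O
Why: O-carbamoylation by nucleophilic acyl substitution of the phenoxide on the carbamoyl chloride; 2 has a single hydroxyl, and the carbamate installed is the directing group for both metalations.

Step 3
Reactants: 3 3-methoxy-5-propylphenyl N,N-diethylcarbamate
Product: 5 2-chloro-3-methoxy-5-propylphenyl N,N-diethylcarbamate, via C2-lithiated carbamate 4 (not isolated)
Conditions: s-BuLi, TMEDA, THF, −78 °C; then C2Cl6, −78 °C to rt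
Reagents that add atoms: hexachloroethane, ClC(Cl)(Cl)C(Cl)(Cl)Cl (the chlorine of 5); sec-butyllithium, CCC(C)[Li] (the lithium of 4 only)
Why: directed ortho-metalation; the hydrogen between carbamate and methoxy (the future C3') is acidified and chelated by both oxygen groups, so s-BuLi/TMEDA should remove it in preference to the other ring hydrogens, and hexachloroethane transfers chlorine to the aryllithium while −78 °C keeps the lithiated carbamate from rearranging.

Step 4
Reactants: 5 2-chloro-3-methoxy-5-propylphenyl N,N-diethylcarbamate
Product: 7 2-chloro-6-iodo-3-methoxy-5-propylphenyl N,N-diethylcarbamate, via C6-lithiated chlorocarbamate 6 (not isolated)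
Conditions: s-BuLi, TMEDA, THF, −78 °C; then I2 in THF, −78 °C to rt; aq. Na2S2O3 wash
Reagents that add atoms: iodine, II (the iodine of 7); sec-butyllithium, CCC(C)[Li] (the lithium of 6 only)
Why: second directed ortho-metalation; with the doubly activated site blocked by chlorine, the carbamate (a much stronger director than methoxy) should guide the base to its one remaining ortho hydrogen (the future C1', next to propyl), and iodine traps the anion; the anion is meta to chlorine so no aryne can form, and the cold quench forestalls the anionic ortho-Fries shift.

Step 5
Reactants: 7 2-chloro-6-iodo-3-methoxy-5-propylphenyl N,N-diethylcarbamate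
Product: 8 2-chloro-6-iodo-3-methoxy-5-propylphenol
Conditions: NaOH, EtOH/H2O, reflux; then aq. HCl
Reagents that add atoms: none
Why: base hydrolysis of a carbamate by addition–elimination at the carbonyl; the 2,6-dihalophenoxide is a good leaving group, the carbamic acid left behind decarboxylates, and aryl iodide, aryl chloride and methyl ether are inert to hot aqueous-ethanolic hydroxide.

Step 6
Reactants: 8 2-chloro-6-iodo-3-methoxy-5-propylphenol
Product: 9 2-(benzyloxy)-3-chloro-1-iodo-4-methoxy-6-propylbenzene
Conditions: BnBr, K2CO3, DMF, 60 °C
Reagents that add atoms: benzyl bromide, BrCc1ccccc1
Why: Williamson benzylation; the acidic 2,6-dihalophenol is fully ionised by K2CO3 in DMF, and the unhindered benzylic bromide should react despite the two ortho halogens.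

Step 7
Reactants: 10 olivetolic acid
Product: 11 benzyl 2,4-dihydroxy-6-pentylbenzoate
Conditions: BnBr (1.05 equiv), KHCO3, DMF, rt
Reagents that add atoms: benzyl bromide, BrCc1ccccc1
Why: carboxylate O-alkylation (SN2); KHCO3 ionises only the carboxylic acid and not the phenols, so one equivalent of benzyl bromide should give the ester alone, and room temperature avoids decarboxylation of the salicylic-type acid.

Step 8
Reactants: 9 2-(benzyloxy)-3-chloro-1-iodo-4-methoxy-6-propylbenzene; 11 benzyl 2,4-dihydroxy-6-pentylbenzoate; 12 carbon monoxide
Product: 13 benzyl 4-{[2-(benzyloxy)-3-chloro-4-methoxy-6-propylbenzoyl]oxy}-2-hydroxy-6-pentylbenzoate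
Conditions: Pd(OAc)2 (5 mol %), Xantphos (6 mol %), CO (1 atm), Et3N, toluene, 90 °C
Reagents that add atoms: none
Why: Pd(OAc)2 is reduced in the flask to a Xantphos-bound zerovalent palladium species, which inserts into the C1'–I bond of 9; coordination and migratory insertion of 12 then give a divalent aroylpalladium iodide. The C4 phenoxide of 11, formed with Et3N, displaces iodide at palladium, and C–O reductive elimination (or direct attack at the acyl carbon) releases 13 and returns zerovalent palladium, so the C1'–carbonyl bond and the carbonyl–O(C4) bond are made in one catalytic turnover. The closest known reaction type is the palladium-catalysed carbonylative esterification (aryloxycarbonylation) of aryl iodides with phenols under CO. No ring is closed and no stereocentre is created. Three selectivities are needed: iodine over chlorine, secured by the much weaker C–I bond under conditions where an electron-rich aryl chloride is inert; the C4 hydroxyl over the C2 hydroxyl, secured by the hydrogen bond that ties the C2 hydroxyl to the benzyl ester carbonyl and by its more crowded position; and CO insertion ahead of direct C–O coupling or palladation of the neighbouring benzyl group, which the CO atmosphere and the wide bite angle of Xantphos favour. The two ortho substituents at C1' slow oxidative addition but should speed insertion, because the acyl group moves the crowded carbon one atom away from the metal. A small excess of 11 and full conversion of 9 are planned so that the only arene left to separate is a polar phenol.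

Step 9
Reactants: 13 benzyl 4-{[2-(benzyloxy)-3-chloro-4-methoxy-6-propylbenzoyl]oxy}-2-hydroxy-6-pentylbenzoate
Product: 14 4-[(3-chloro-2-hydroxy-4-methoxy-6-propylbenzoyl)oxy]-2-hydroxy-6-pentylbenzoic acid
Conditions: H2 (1 atm), Pd/C (5 wt % Pd), EtOAc, rt, stopped after uptake of 2 equiv
Reagents that add atoms: none
Why: catalytic hydrogenolysis of benzylic C–O bonds; the benzyl ether and benzyl ester are cleaved at room temperature and 1 atm, while in a neutral, base-free aprotic solvent hydrogenolysis of an aryl chloride is much slower, so C3'–Cl, the aryl ester and the methyl ether should survive and the acid is never heated.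

## Compound list

1 | 5-propylresorcinol (5-propylbenzene-1,3-diol) | CCCc1cc(O)cc(O)c1 | starting material
2 | 3-methoxy-5-propylphenol | CCCc1cc(O)cc(OC)c1 | intermediate
3 | 3-methoxy-5-propylphenyl N,N-diethylcarbamate | CCCc1cc(OC)cc(OC(=O)N(CC)CC)c1 | intermediate
4 | {2-[(diethylcarbamoyl)oxy]-6-methoxy-4-propylphenyl}lithium | CCCc1cc(OC)c([Li])c(OC(=O)N(CC)CC)c1 | intermediate (not isolated)
5 | 2-chloro-3-methoxy-5-propylphenyl N,N-diethylcarbamate | CCCc1cc(OC)c(Cl)c(OC(=O)N(CC)CC)c1 | intermediate
6 | {3-chloro-2-[(diethylcarbamoyl)oxy]-4-methoxy-6-propylphenyl}lithium | CCCc1cc(OC)c(Cl)c(OC(=O)N(CC)CC)c1[Li] | intermediate (not isolated)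
7 | 2-chloro-6-iodo-3-methoxy-5-propylphenyl N,N-diethylcarbamate | CCCc1cc(OC)c(Cl)c(OC(=O)N(CC)CC)c1I | intermediate
8 | 2-chloro-6-iodo-3-methoxy-5-propylphenol | CCCc1cc(OC)c(Cl)c(O)c1I | intermediate
9 | 2-(benzyloxy)-3-chloro-1-iodo-4-methoxy-6-propylbenzene | CCCc1cc(OC)c(Cl)c(OCc2ccccc2)c1I | intermediate
10 | olivetolic acid (2,4-dihydroxy-6-pentylbenzoic acid) | CCCCCc1cc(O)cc(O)c1C(=O)O | starting material
11 | benzyl 2,4-dihydroxy-6-pentylbenzoate | CCCCCc1cc(O)cc(O)c1C(=O)OCc1ccccc1 | intermediate
12 | carbon monoxide | [C-]#[O+] | starting material
13 | benzyl 4-{[2-(benzyloxy)-3-chloro-4-methoxy-6-propylbenzoyl]oxy}-2-hydroxy-6-pentylbenzoate | CCCCCc1cc(OC(=O)c2c(CCC)cc(OC)c(Cl)c2OCc2ccccc2)cc(O)c1C(=O)OCc1ccccc1 | intermediate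
14 | 4-[(3-chloro-2-hydroxy-4-methoxy-6-propylbenzoyl)oxy]-2-hydroxy-6-pentylbenzoic acid | CCCCCc1cc(OC(=O)c2c(CCC)cc(OC)c(Cl)c2O)cc(O)c1C(=O)O | target

## Step count and least certain steps

Total step count: 9. Longest linear sequence: 8 (steps 1 to 6, then 8 and 9); step 7 is the one-step side branch.

**Step 8 (key step).** Oxidative addition at the electron-rich, doubly ortho-substituted C1'–I bond may be slow. That would leave room for hydrodeiodination or palladation of the neighbouring benzyl group. Capture of the aroylpalladium by the weakly nucleophilic phenol may also lag, or acylation may not stop at the C4 hydroxyl. Fallback: from 9, iodine–magnesium exchange with iPrMgCl·LiCl (THF, 0 °C) should give [2-(benzyloxy)-3-chloro-4-methoxy-6-propylphenyl]magnesium chloride F1. Carboxylation with CO2 and acidic work-up (aq. HCl) should then give 2-(benzyloxy)-3-chloro-4-methoxy-6-propylbenzoic acid F2. Trifluoroacetic anhydride in toluene at rt would convert this acid into 2-(benzyloxy)-3-chloro-4-methoxy-6-propylbenzoic trifluoroacetic anhydride F3, which acylates the C4 hydroxyl of 11 and rejoins the route at 13. This is the classical mixed-anhydride esterification for hindered benzoic acids; it gives up the carbonylative shortcut but not the protecting-group plan.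

**Step 4.** The carbamoyl group may migrate from oxygen to the lithiated carbon if the anion warms before the quench. Metalation at the site crowded by the propyl group may be incomplete, and some metalation next to the methoxy group is possible. Fallback: from 5, deprotonation with lithium 2,2,6,6-tetramethylpiperidide in the presence of Me3SiCl (THF, −78 °C) would silylate the anion as it forms. This should give 2-chloro-3-methoxy-5-propyl-6-(trimethylsilyl)phenyl N,N-diethylcarbamate F4. Ipso-iododesilylation with ICl (CH2Cl2, 0 °C) would then rejoin the route at 7.

**Step 9.** Over-reduction may remove the C3' chlorine, above all if the reaction must be prolonged to cleave the crowded C2' benzyl ether. Fallback: from 13, non-reductive debenzylation with BCl3 and pentamethylbenzene as cation scavenger (CH2Cl2, −78 °C) should cleave both the benzyl ether and the benzyl ester without any reducing agent and arrive directly at 14. This path makes no new compound and is entered as F0.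

**Step 5.** Hydrolysis of the carbamate, shielded by chlorine and iodine, may stall. Forcing it with more heat and base risks loss of iodine and general degradation. Fallback: from 7, reductive cleavage with Cp2Zr(H)Cl (THF, rt) delivers hydride to the carbamate carbonyl and releases the aryloxide under non-hydrolytic conditions, rejoining the route at 8. This path makes no new compound and is entered as F0.

**Step 1.** Methylation of two equivalent hydroxyls is statistical, so over-methylation and unreacted diol lower the throughput. Fallback: from 1, exhaustive methylation (Me2SO4, K2CO3, acetone, reflux) should give 1,3-dimethoxy-5-propylbenzene F5. Mono-demethylation with NaSEt (DMF, 140 °C) should stop at the phenoxide, which resists a second thiolate attack, and rejoin the route at 2.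

## Further compounds

F1 | step 8 | [2-(benzyloxy)-3-chloro-4-methoxy-6-propylphenyl]magnesium chloride | CCCc1cc(OC)c(Cl)c(OCc2ccccc2)c1[Mg]Cl
F2 | step 8 | 2-(benzyloxy)-3-chloro-4-methoxy-6-propylbenzoic acid | CCCc1cc(OC)c(Cl)c(OCc2ccccc2)c1C(=O)O
F3 | step 8 | 2-(benzyloxy)-3-chloro-4-methoxy-6-propylbenzoic trifluoroacetic anhydride | CCCc1cc(OC)c(Cl)c(OCc2ccccc2)c1C(=O)OC(=O)C(F)(F)F
F4 | step 4 | 2-chloro-3-methoxy-5-propyl-6-(trimethylsilyl)phenyl N,N-diethylcarbamate | CCCc1cc(OC)c(Cl)c(OC(=O)N(CC)CC)c1[Si](C)(C)C
F0 | step 9 | none | none
F0 | step 5 | none | none
F5 | step 1 | 1,3-dimethoxy-5-propylbenzene | CCCc1cc(OC)cc(OC)c1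
A1 | alternative 1 | 4-chloro-1-ethoxy-1,3-bis(trimethylsilyloxy)buta-1,3-diene (double-bond geometry not defined) | CCOC(O[Si](C)(C)C)=CC(O[Si](C)(C)C)=CCl
A2 | alternative 1 | 1,1-dimethoxyhex-1-en-3-one | CCCC(=O)C=C(OC)OC
A3 | alternative 1 | ethyl 3-chloro-2-hydroxy-4-methoxy-6-propylbenzoate | CCCc1cc(OC)c(Cl)c(O)c1C(=O)OCC
A4 | alternative 2 | dibenzyl malonate | O=C(CC(=O)OCc1ccccc1)OCc1ccccc1
A5 | alternative 2 | (E)-non-3-en-2-one | CCCCC/C=C/C(C)=O
A6 | alternative 2 | benzyl (1S,6R)-2,4-dioxo-6-pentylcyclohexane-1-carboxylate (drawn enantiomer of the racemic trans compound) | CCCCC[C@@H]1CC(=O)CC(=O)[C@H]1C(=O)OCc1ccccc1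
A7 | alternative 3 | benzyl 4-(hex-2-ynoyloxy)-2-hydroxy-6-pentylbenzoate | CCCCCc1cc(OC(=O)C#CCCC)cc(O)c1C(=O)OCc1ccccc1
A8 | alternative 3 | 2-chloro-1,3-dimethoxy-1-(trimethylsilyloxy)buta-1,3-diene (double-bond geometry not defined) | C=C(OC)C(Cl)=C(OC)O[Si](C)(C)C
A9 | alternative 3 | benzyl 4-[(3-chloro-2-hydroxy-4-methoxy-6-propylbenzoyl)oxy]-2-hydroxy-6-pentylbenzoate | CCCCCc1cc(OC(=O)c2c(CCC)cc(OC)c(Cl)c2O)cc(O)c1C(=O)OCc1ccccc1
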